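South-west's target, as a fraction of the charge, climbs at 0.0372 min⁻¹ from 8.00 min to 20.0 min. That stretch is nearly straight, so I freeze its slope and build on it. In each flask the solid substrate dissolves while the second substrate is fed, and the free enzyme makes the target.

| flask | solid substrate | second substrate | free enzyme | remark | time |
|---|---|---|---|---|---|
| south-west | 0.10 M | 1.1 equiv (fed, over 15 min) | 0.014 mol% | run made earlier |  |
| east | 0.10 M | 1.1 equiv (fed, over 15 min) | 0.022 mol% | run made earlier |  |
| south | 0.15 M | 1.1 equiv (fed, over 15 min) | 0.01 mol% | run made earlier |  |
| flask | 0.10 M | 1.10 equiv (fed, over 15 min) | 0.01 mol% |  | 40 min |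

| run | time / min | target / % |
|---|---|---|
| south-west | 1.50 | 1.6 |
| south-west | 5.00 | 12.0 |
| south-west | 8.00 | 24.1 |
| south-west | 12.0 | 40.3 |
| south-west | 20.0 | 68.8 |
| south-west | 25.0 | 81.8 |
| east | 2.00 | 3.8 |
| east | 3.00 | 7.3 |
| east | 5.00 | 15.5 |
| east | 8.00 | 29.6 |
| east | 15.0 | 60.9 |
| east | 25.0 | 89.1 |
| south | 2.00 | 2.8 |
| south | 6.00 | 12.3 |
| south | 12.0 | 27.6 |
| south | 15.0 | 34.6 |
| south | 25.0 | 54.6 |

(readings scatter by 0.5 percentage points)

- as a solid, counted per litre of solution: solid substrate
- at the start none of the solid substrate is in solution

* amount of target in percent of the solid substrate charged, at 8.0 min, 20 min and 40 min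

The inverse of the steady slope is the crossing time: the minutes the whole charge would take at that slope. East climbs at 0.0447 min⁻¹ from 8.00 min to 15.0 min. South-west, east and the new flask share one charge of solid substrate and one feed of second substrate, so I split the crossing time into a fixed part and an enzyme part that I take to go inversely with the loading.

crossing time, south-west = 26.8 min; east = 22.4 min

enzyme part, south-west = 12.3 min; fixed part = 14.5 min

crossing time of the new flask = 31.8 min

The south-west line starts 1.53 min late. With that delay, my line puts the new flask at 20.4% at 8.0 min and 58.1% at 20 min.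

The weak link is the line itself, which for the new flask reaches the whole charge at 33.3 min, before 40 min. So I reforge the tail. In south-west, the rate at which the untaken fraction falls from 20.0 min to 25.0 min, times the crossing time, is 2.89; in east, from 15.0 min to 25.0 min, the same product is 2.86. Carried to the new flask, this gives:

target at 40 min = 93.2%

The forecast says 20.3%, 59% and 89%, holding that “a partial dissolution limit seems likely”. Its last value is lower than my 93.2%.

The flask gives 19.5%, 60.9% and 83.5%.

    starting material + free enzyme ⇌ first complex (K = 42.7 M⁻¹, k = 1080 M⁻¹ s⁻¹)
    first complex → loaded enzyme + first product (k = 156 s⁻¹)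
    second substrate + loaded enzyme ⇌ second complex (K = 12.4 M⁻¹, k = 485 M⁻¹ s⁻¹)
    second complex → free enzyme + target (k = 153 s⁻¹)
    second substrate + target → over-reaction product (k = 0.00575 M⁻¹ s⁻¹)
    starting material + second substrate → uncatalysed product (k = 1.90 × 10⁻⁴ M⁻¹ s⁻¹)
    solid substrate ⇌ starting material, rate k7*(cs7 - [starting material]) while solid is left; crystals form when [starting material] > cs7 (solubility = 0.0690 M, k = 0.00124 s⁻¹)

Between 8.0 min and 20 min the flask's crossing time reads 29.0 min, against my 31.8 min. For south, counting enzyme per litre and scaling by its larger charge, the same sum gives 39.0 min, and its readings from 6.00 min to 15.0 min give 40.4 min. My tail ran toward the whole charge, but in the flask second substrate also consumes target to form over-reaction product. At 40 min the flask with that step holds 83.5% of target; the same flask without it holds 99.8%.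

All runs are calculated with made-up constants, noise included.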